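## The problem

Labdane locants are used for all ring compounds: C1–C10 form the decalin (C5 the ring-fusion CH, C10 the ring-fusion carbon bearing methyl C20), C11–C16 the chain on C9, C17 the methyl on C8, C18 the oxygenated carbon and C19 the methyl on C4. CIP descriptors are written out and take precedence over any stereochemistry the labdane name might imply.

Target 17 is a trans-fused decalin (rings A and B) whose C9 carries a chain ending in a 2-substituted buta-1,3-diene (C13(=C16)–C14=C15). Six contiguous stereocentres (C3, C4, C5, C8, C9, C10) surround the decalin, and three of them (C4, C8, C10) are fully substituted. The C9 chain is axial, trans to C20 and cis to the equatorial tertiary hydroxyl on C8. This is the reverse of the usual labdane arrangement, and since C9 never has a neighbouring carbonyl it must be set when the C9–C10 bond forms. In ring A the C3 acetoxy group and the C18 hydroxymethyl group are both equatorial; this is the imprint of an E-configured epoxy alcohol terminus opened with inversion at C4. C3 and C4 can therefore be set by a reagent, and they can relay to C5 and C10 through an E olefin and to C9 and C8 through a Z olefin. The fragile groups are the diene (acid, dienophiles, radicals), the tertiary C8 alcohol (elimination, or ether formation with the diene under acid) and the 1,3-related secondary acetate and primary alcohol (acyl shift to the primary oxygen under base). The enabling feature is that the C8 oxygen lies five atoms from C13 (O–C8–C9–C11–C12–C13). If C13 is a carboxyl carbon, that oxygen can end a cation–olefin cascade running C4→C5 and C10→C9, and anti addition across a chair-folded Z C8=C9 olefin gives exactly the trans C9/C10 and cis C9/C8–O relationships.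

## Retrosynthesis

**Protecting-group end (17 ⇒ 16 ⇒ 15).** The O–Si bond at C18 and the O–acyl bond at C3 are cut. The primary oxygen has to be masked while the secondary one is acetylated, and it has to be masked from the epoxy alcohol stage onwards anyway, so one tert-butyldiphenylsilyl group serves throughout. The acetate is introduced late because it would not survive hydride reduction of the lactone or carbonate in methanol. The forward steps must acetylate C3–OH beside the tertiary C8–OH (diene diol 15 to acetate 16) and then free O18 without base, so that the acetate stays on O3.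

**Diene (15 ⇒ 14).** The C13=C16 and C14=C15 double bonds are cut, and both methylene carbons are returned to ethylene, leaving terminal alkyne 14. The shorter neighbour, opening lactone 11 with a vinyl metal and methylenating the vinyl ketone, was set aside for three reasons: δ-lactones tend to add a second equivalent, the vinyl ketone is a Michael acceptor, and its hemiketal form resists methylenation. Dehydrating a tertiary allylic alcohol would give olefin isomers. The alkyne is inert to everything before it, and ethylene enyne metathesis makes the diene under neutral conditions with free hydroxyls present. The forward reaction must turn over on an alkyne that has no propargylic heteroatom.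

**Alkyne (14 ⇒ 12 ⇒ 11).** The C13≡C14 bond is cut back to the aldehyde carbon of lactol 12 (open form 13), and the lactol goes back to lactone 11 by one reduction level. This uses the lactone carbonyl C13 directly as the handle and costs two routine steps. The forward reactions must stop the hydride reduction at the lactol and homologate through the small equilibrium share of 13.

**Key disconnection (11 ⇒ 10).** C4–C5, C9–C10 and C8–O are cut together, unfolding the tricyclic lactone 11 into the acyclic epoxy acid 10. Stepwise annulation would have to build three fully substituted centres one after another. A polyene cyclisation ending by proton loss would leave the C8 oxygen to be added later to a hindered olefin with no face control. A 1,3-diene could not be carried through the cation cascade at all, so the carboxyl group both ends the cascade and stores C13. Precursor 10 has one oxirane (two stereocentres) and two olefin geometries in place of three rings and six stereocentres. The forward reaction must ionise the oxirane at C4, fold chair–chair and end at the carboxyl oxygen.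

**Epoxy acid (10 ⇒ 9 ⇒ 7 ⇒ 6).** The ester is hydrolysed last, the O–Si bond and the two oxirane C–O bonds are cut, and E allylic alcohol 6 remains. The methyl ester is kept through the titanium-catalysed epoxidation because a free acid would bind the catalyst. The silyl group is chosen bulky and weakly basic so that the Lewis acid of the key step binds the oxirane oxygen and not a chelate. The asymmetric epoxidation of 6 to 7 is the only step that sets absolute configuration; silylation then gives 9.

**Allylic alcohol (6 ⇒ 5).** The C14–O bond is cut to a C–H bond of triene ester 5. Building the terminus by olefination would cost about five steps. The forward reaction must pick the terminal E methyl group among three trisubstituted olefins.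

**Chain (5 ⇒ 4 ⇒ 2 + 3; 2 ⇒ 1).** The C2–C3 bond of the ester chain is cut, giving allylic bromide 2 and dimethyl malonate 3 by way of malonate 4. The Z olefin is bought in (2Z,6E)-farnesol 1 and not made: a Wittig reaction on a methyl ketone or a Claisen rearrangement of a tertiary allylic alcohol would give E/Z mixtures at exactly the olefin that controls C9. The forward steps must substitute without allylic transposition or loss of geometry.

## Roads not taken

**Alternative 1:** Ring B is cut at C7–C8 and C9–C10. A ring-A vinylcyclohexene A2 (diene C10=C5–C6=C7, C3/C18 diol as acetonide) and citraconic anhydride A3 would combine in a thermal or high-pressure Diels–Alder reaction to the endo adduct A1.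
- Merits: the route is convergent, both partners are small, and the cis anhydride guarantees that C11 on C9 and the C8 substituent that later becomes oxygen are cis. Quaternary C10 is made in the same step, and no cation chemistry or pure Z olefin is needed. In convergence and raw-material cost this road is better than the chosen one.
- Weak points: each new σ bond ends at a fully substituted carbon (C10 of A2, C8 of A3), so forcing conditions are expected. The diene faces differ only through the remote C4 substituents, so C10 is poorly tied to C3/C4, and the endo/exo ratio decides C8/C9 against C10. After A1, C5 must still be set by reducing C5=C6, the two anhydride carbonyls must be told apart, the carbon on C8 must be degraded to hydroxyl with retention, and C11 must be extended by C12–C16. A2 also needs its own enantioselective synthesis.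
- Comparison: the chosen plan sets against this that lactone 11 leaves the key step with the C8 oxygen, C5 and the C11–C13 chain in place, five functional-group steps from 17.

**Alternative 2:** Only C9–C11 is cut, within a monocyclic ring B. The malonic half-ester A5 of 4-hydroxy-4-methylcyclohexa-2,5-dienone would lose CO2 under a cinchona-derived amine–thiourea catalyst and add to one enone terminus, giving the cis-fused lactone enone A4.
- Merits: the step is catalytic and enantioselective, and starts from an achiral quinol. C8 already carries its oxygen and methyl, and the five-membered lactone enforces the cis C8/C9 relationship. In certainty of that relationship and in cost it is at least the equal of the chosen plan.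
- Weak points: A4 holds ring B and two of six stereocentres. Ring A, with quaternary C4 and C10 plus C3 and C5, must be annulated onto the C5 ketone and the C10 methylene, and C10 needs two alkylations with the methyl ending trans to C11. The C6=C7 enone must be removed, and the lactone carbonyl is C12, so C13–C16 need a further C–C bond.
- Comparison: the chosen plan sets against this that C1–C13 and all six stereocentres are present after one step from a chain made in seven.

**Alternative 3:** C9–C11 and C8–O are cut on a finished decalin. The trisubstituted olefin A7 (C8=C9, C9 unsubstituted, 3,18-bis-pivalate) would take up a carboxymethyl radical generated by Mn(OAc)3; oxidation at C8 and carboxyl capture give the cis γ-lactone A6.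
- Merits: the radical should approach C9 from the face opposite the axial C20 methyl, which is the unusual chain orientation of 17, and a five-membered lactone can only close cis. C9 and C8 therefore follow the bias of a rigid ring, arguably more predictable than the folding of a Z olefin in the chosen key step.
- Weak points: A7 is itself a trans-decalin with four stereocentres and a regiodefined olefin. Making it enantioselectively needs its own polyene cyclisation or a long annulation sequence, so the central problem returns one stage earlier. The hot acidic oxidising medium invites allylic oxidation and elimination from the C8 cation. The lactone carbonyl is C12, so C13 with its methylene and vinyl groups needs another C–C bond, and a primary hydroxyl must then be told from the tertiary one.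
- Comparison: this road is stronger at C9 and weaker in step economy. The chosen plan answers by forming both rings and the C8–O bond and delivering C13 at the right oxidation level in one operation.

Key step: step 8

Remark on the chemistry: (2Z,6E)-farnesol (1) is assumed to be bought as the single 2Z,6E isomer.

## Route

Step 1
Reactants: 1 (2Z,6E)-farnesol
Product: 2 (2Z,6E)-farnesyl bromide, (2Z,6E)-1-bromo-3,7,11-trimethyldodeca-2,6,10-triene
Conditions: PBr3 (0.4 equiv), Et2O, −10 °C
Reagents that add atoms: phosphorus tribromide, BrP(Br)Br
Why: Bromination of a primary allylic alcohol through its phosphite ester is an SN2 displacement at low temperature, so the 2Z geometry and the position of the olefin should be kept; the bromide is used at once.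

Step 2
Reactants: 2 (2Z,6E)-farnesyl bromide; 3 dimethyl malonate
Product: 4 dimethyl 2-[(2Z,6E)-3,7,11-trimethyldodeca-2,6,10-trien-1-yl]propanedioate
Conditions: NaH, excess 3, THF, 0 °C → rt
Reagents that add atoms: none
Why: Malonic ester alkylation: the soft malonate anion displaces the primary allylic bromide at C1 (SN2, not SN2′), and the excess of 3 suppresses dialkylation.

Step 3
Reactants: 4 dimethyl farnesylmalonate
Product: 5 methyl (4Z,8E)-5,9,13-trimethyltetradeca-4,8,12-trienoate
Conditions: LiCl, H2O (2 equiv), DMSO, 150 °C
Reagents that add atoms: none
Why: Krapcho dealkoxycarbonylation: chloride demethylates one ester, the carboxylate loses CO2 and water protonates the ester enolate; the medium is close to neutral, so the isolated trisubstituted olefins should neither migrate nor isomerise.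

Step 4
Reactants: 5 methyl (4Z,8E)-5,9,13-trimethyltetradeca-4,8,12-trienoate
Product: 6 methyl (4Z,8E,12E)-14-hydroxy-5,9,13-trimethyltetradeca-4,8,12-trienoate
Conditions: SeO2 (0.2 equiv), salicylic acid (0.1 equiv), t-BuOOH (3 equiv), CH2Cl2, 0 °C → rt, stopped at partial conversion
Reagents that add atoms: selenium dioxide, O=[Se]=O (transfers the oxygen); tert-butyl hydroperoxide, CC(C)(C)OO (restores it)
Why: Riley allylic oxidation (ene reaction, then [2,3]-sigmatropic shift) attacks the most accessible, terminal trisubstituted olefin at the methyl group trans to the chain, which gives the 12E allylic alcohol; catalytic selenium and partial conversion limit over-oxidation and attack on the inner olefins.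

Step 5
Reactants: 6 methyl (4Z,8E,12E)-14-hydroxy-5,9,13-trimethyltetradeca-4,8,12-trienoate
Product: 7 methyl (4Z,8E)-11-[(2R,3R)-3-(hydroxymethyl)-3-methyloxiran-2-yl]-5,9-dimethylundeca-4,8-dienoate
Conditions: Ti(OiPr)4 (10 mol%), D-(−)-diethyl tartrate (12 mol%), t-BuOOH (2 equiv, anhydrous), 4 Å molecular sieves, CH2Cl2, −20 °C
Reagents that add atoms: tert-butyl hydroperoxide, CC(C)(C)OO
Why: Sharpless asymmetric epoxidation: only the olefin of the titanium-bound allylic alcohol is oxidised, and for E-2-methylalk-2-en-1-ols D-(−)-tartrate gives the (2R,3R)-oxirane (L-(+)-tartrate gives 2S,3S), a substrate class known for high enantioselectivity; this fixes C3 and C4 of the target.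

Step 6
Reactants: 7 epoxy alcohol; 8 tert-butyl(chloro)diphenylsilane
Product: 9 methyl (4Z,8E)-11-[(2R,3R)-3-({[tert-butyl(diphenyl)silyl]oxy}methyl)-3-methyloxiran-2-yl]-5,9-dimethylundeca-4,8-dienoate
Conditions: imidazole, DMF, 0 °C → rt
Reagents that add atoms: none
Why: Imidazole-promoted silylation of a primary alcohol; the basic medium leaves the oxirane untouched, and the bulky, weakly basic silyl ether is chosen to survive the Lewis acid of step 8.

Step 7
Reactants: 9 silyl-protected epoxy ester
Product: 10 (4Z,8E)-11-[(2R,3R)-3-({[tert-butyl(diphenyl)silyl]oxy}methyl)-3-methyloxiran-2-yl]-5,9-dimethylundeca-4,8-dienoic acid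
Conditions: LiOH·H2O, THF/MeOH/H2O, 0 °C → rt; then cold aq. citric acid to pH 5
Reagents that add atoms: lithium hydroxide, [Li+].[OH-]
Why: Ester saponification by acyl–oxygen cleavage; the trisubstituted oxirane and the silyl ether are stable to LiOH at room temperature, and buffered acidification frees the acid without opening the oxirane; the acid is used promptly.

Step 8
Reactants: 10 epoxy dienoic acid
Product: 11 (3R,4S,5S,8S,9R,10R)-18-[tert-butyl(diphenyl)silyl]oxy-3-hydroxy-14,15,16-trinorlabdan-13,8-olide (δ-lactone, carbonyl C13, ring oxygen on C8)
Conditions: MeAlCl2 (3 equiv), CH2Cl2, high dilution, −78 °C; Et3N, then aq. potassium sodium tartrate (KNaC4H4O6)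
Reagents that add atoms: none
Why: The first equivalent of MeAlCl2 removes the carboxyl proton as methane and a further equivalent binds the oxirane oxygen, so the C4–O bond ionises at the tertiary carbon while the 8E olefin attacks from the rear; the reaction type is the known Lewis-acid, epoxide-initiated cation–olefin polycyclisation ended by a carboxyl group (polyene lactonisation). Ring A closes 6-endo (C4–C5, inversion at C4, C3 keeps its oxygen as the equatorial alcohol), ring B closes 6-endo (C9–C10), and the lactone closes when the carboxylate oxygen captures the tertiary C8 cation, a six-membered closure that is 6-endo with respect to the C8=C9 π bond. C5 and C10 come from anti addition across the E olefin in a chair, which gives the trans ring fusion on the face dictated by the (2R,3R)-oxirane. C9 and C8 come from anti addition across the Z olefin in the second chair, which puts C11 axial (trans to C20) and the new C8–O bond equatorial (cis to C11). The step needs opening at C4 and not C3, propagation without proton loss, and chair–chair folding. The tertiary centre and the non-chelating silyl ether favour the first, the low temperature and the internal carboxylate favour the second, and the third is helped because an axial C11 tether can reach C8 only equatorially, so any product with C11 axial must have the correct C8.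

Step 9
Reactants: 11 tricyclic δ-lactone
Product: 12 (3R,4S,5S,8S,9R,10R)-18-[tert-butyl(diphenyl)silyl]oxy-8,13-epoxy-14,15,16-trinorlabdane-3,13-diol (lactol, both C13 epimers)
Conditions: i-Bu2AlH (2.5 equiv), CH2Cl2, −78 °C; aq. potassium sodium tartrate (KNaC4H4O6)
Reagents that add atoms: none
Why: Partial reduction of a lactone: the tetrahedral aluminium hemiacetal is stable at −78 °C, so reduction should stop at the lactol; one equivalent is consumed by C3–OH and the silyl ether is inert.

Step 10
Reactants: 12 lactol
Product: 14 (3R,4S,5S,8S,9R,10R)-18-[tert-butyl(diphenyl)silyl]oxy-15,16-dinorlabd-13-yne-3,8-diol, via seco hydroxy aldehyde 13 (not isolated)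
Conditions: dimethyl (1-diazo-2-oxopropyl)phosphonate, K2CO3, MeOH, 0 °C → rt
Reagents that add atoms: dimethyl (1-diazo-2-oxopropyl)phosphonate, CC(=O)C(=[N+]=[N-])P(=O)(OC)OC
Why: Seyferth–Gilbert homologation in its Ohira–Bestmann form: the lactol is in equilibrium with hydroxy aldehyde 13, which adds the diazomethylphosphonate anion made in the flask, loses phosphate and N2 and rearranges by 1,2-hydrogen shift to the terminal alkyne; the carbonate base is mild and no stereocentre is α to the aldehyde.

Step 11
Reactants: 14 alkyne diol
Product: 15 (3R,4S,5S,8S,9R,10R)-18-[tert-butyl(diphenyl)silyl]oxylabda-13(16),14-diene-3,8-diol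
Conditions: ethylene (1 atm), second-generation Grubbs catalyst RuCl2(=CHPh)(PCy3)(H2IMes) (10 mol%), toluene, 60 °C
Reagents that add atoms: ethylene, C=C
Why: Cross enyne metathesis with ethylene: the ruthenium methylidene adds to the alkyne and ethylene turns over the resulting vinylcarbene, giving the 2-substituted buta-1,3-diene directly; free secondary and tertiary hydroxyls are tolerated and the ethylene atmosphere keeps the diene out of secondary metathesis.

Step 12
Reactants: 15 diene diol
Product: 16 (3R,4S,5S,8S,9R,10R)-18-[tert-butyl(diphenyl)silyl]oxy-8-hydroxylabda-13(16),14-dien-3-yl acetate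
Conditions: Ac2O, pyridine, DMAP (cat.), CH2Cl2, 0 °C → rt
Reagents that add atoms: acetic anhydride, CC(=O)OC(C)=O
Why: Nucleophile-catalysed acylation takes the equatorial secondary C3–OH; the tertiary C8–OH is not acylated under these mild conditions.

Step 13
Reactants: 16 silyl-protected acetate
Product: 17 (3R,4S,5S,8S,9R,10R)-8,18-dihydroxylabda-13(16),14-dien-3-yl acetate (target)
Conditions: HF·pyridine, excess pyridine, THF, 0 °C → rt
Reagents that add atoms: none
Why: Fluoride cleaves the Si–O bond in a buffered, slightly acidic medium in which no alkoxide is formed, so the C3 acetate should not shift to O18; the medium is too weakly acidic to ionise the tertiary alcohol or protonate the diene.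

## Compound list

1 | (2Z,6E)-farnesol, (2Z,6E)-3,7,11-trimethyldodeca-2,6,10-trien-1-ol | CC(C)=CCC/C(C)=C/CC/C(C)=C\CO | starting material
2 | (2Z,6E)-1-bromo-3,7,11-trimethyldodeca-2,6,10-triene | CC(C)=CCC/C(C)=C/CC/C(C)=C\CBr | intermediate
3 | dimethyl malonate | COC(=O)CC(=O)OC | starting material
4 | dimethyl 2-[(2Z,6E)-3,7,11-trimethyldodeca-2,6,10-trien-1-yl]propanedioate | CC(C)=CCC/C(C)=C/CC/C(C)=C\CC(C(=O)OC)C(=O)OC | intermediate
5 | methyl (4Z,8E)-5,9,13-trimethyltetradeca-4,8,12-trienoate | CC(C)=CCC/C(C)=C/CC/C(C)=C\CCC(=O)OC | intermediate
6 | methyl (4Z,8E,12E)-14-hydroxy-5,9,13-trimethyltetradeca-4,8,12-trienoate | OC/C(C)=C/CC/C(C)=C/CC/C(C)=C\CCC(=O)OC | intermediate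
7 | methyl (4Z,8E)-11-[(2R,3R)-3-(hydroxymethyl)-3-methyloxiran-2-yl]-5,9-dimethylundeca-4,8-dienoate | COC(=O)CC/C=C(/C)CC/C=C(\C)CC[C@H]1O[C@]1(C)CO | intermediate
8 | tert-butyl(chloro)diphenylsilane | CC(C)(C)[Si](Cl)(c1ccccc1)c1ccccc1 | starting material
9 | methyl (4Z,8E)-11-[(2R,3R)-3-({[tert-butyl(diphenyl)silyl]oxy}methyl)-3-methyloxiran-2-yl]-5,9-dimethylundeca-4,8-dienoate | COC(=O)CC/C=C(/C)CC/C=C(\C)CC[C@H]1O[C@]1(C)CO[Si](c2ccccc2)(c2ccccc2)C(C)(C)C | intermediate
10 | (4Z,8E)-11-[(2R,3R)-3-({[tert-butyl(diphenyl)silyl]oxy}methyl)-3-methyloxiran-2-yl]-5,9-dimethylundeca-4,8-dienoic acid | OC(=O)CC/C=C(/C)CC/C=C(\C)CC[C@H]1O[C@]1(C)CO[Si](c2ccccc2)(c2ccccc2)C(C)(C)C | intermediate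
11 | (3R,4S,5S,8S,9R,10R)-18-[tert-butyl(diphenyl)silyl]oxy-3-hydroxy-14,15,16-trinorlabdan-13,8-olide; C3–O and C18 equatorial, C17/C19/C20 axial on one face, H5, the C9 chain and O8 on the other | O=C1CC[C@@H]2[C@]3(C)CC[C@@H](O)[C@](C)(CO[Si](c4ccccc4)(c4ccccc4)C(C)(C)C)[C@H]3CC[C@]2(C)O1 | intermediate
12 | (3R,4S,5S,8S,9R,10R)-18-[tert-butyl(diphenyl)silyl]oxy-8,13-epoxy-14,15,16-trinorlabdane-3,13-diol (lactol, C13 epimers) | OC1CC[C@@H]2[C@]3(C)CC[C@@H](O)[C@](C)(CO[Si](c4ccccc4)(c4ccccc4)C(C)(C)C)[C@H]3CC[C@]2(C)O1 | intermediate
13 | (3R,4S,5S,8S,9R,10R)-18-[tert-butyl(diphenyl)silyl]oxy-3,8-dihydroxy-14,15,16-trinorlabdan-13-al | O=CCC[C@@H]1[C@]2(C)CC[C@@H](O)[C@](C)(CO[Si](c3ccccc3)(c3ccccc3)C(C)(C)C)[C@H]2CC[C@]1(C)O | intermediate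
14 | (3R,4S,5S,8S,9R,10R)-18-[tert-butyl(diphenyl)silyl]oxy-15,16-dinorlabd-13-yne-3,8-diol | C#CCC[C@@H]1[C@]2(C)CC[C@@H](O)[C@](C)(CO[Si](c3ccccc3)(c3ccccc3)C(C)(C)C)[C@H]2CC[C@]1(C)O | intermediate
15 | (3R,4S,5S,8S,9R,10R)-18-[tert-butyl(diphenyl)silyl]oxylabda-13(16),14-diene-3,8-diol | C=CC(=C)CC[C@@H]1[C@]2(C)CC[C@@H](O)[C@](C)(CO[Si](c3ccccc3)(c3ccccc3)C(C)(C)C)[C@H]2CC[C@]1(C)O | intermediate
16 | (3R,4S,5S,8S,9R,10R)-18-[tert-butyl(diphenyl)silyl]oxy-8-hydroxylabda-13(16),14-dien-3-yl acetate | C=CC(=C)CC[C@@H]1[C@]2(C)CC[C@@H](OC(C)=O)[C@](C)(CO[Si](c3ccccc3)(c3ccccc3)C(C)(C)C)[C@H]2CC[C@]1(C)O | intermediate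
17 | (3R,4S,5S,8S,9R,10R)-8,18-dihydroxylabda-13(16),14-dien-3-yl acetate | C=CC(=C)CC[C@@H]1[C@]2(C)CC[C@@H](OC(C)=O)[C@](C)(CO)[C@H]2CC[C@]1(C)O | target

## Step count and risk

Total step count: 13. Longest linear sequence: 13 steps, from 1 to 17.

**Step 8 (key step).** The most likely failure is early termination, by proton loss after ring A or at the C8 cation. The oxirane may also open at C3 or undergo a hydride shift, because the silyloxymethyl group withdraws electron density from C4. Boat folding at the Z olefin would erode control of C9. The fallback leaves cation chemistry and sets out from ester 9. Trivalent titanium (Cp2TiCl, made from Cp2TiCl2 and Mn dust, THF, rt) opens the oxirane homolytically; the radical closes rings A and B through the same chair folding and ends by hydrogen loss to the exocyclic olefin, giving the bicyclic hydroxy ester F1. The C4 radical is planar, and the bulkier silyloxymethyl group should take the equatorial position. LiOH gives the acid F2. Iodolactonisation (I2, NaHCO3, aqueous MeCN) closes the δ-lactone on C8 from the only side the axial chain can reach and gives the iodomethyl lactone F3. Bu3SnH with AIBN reduces the C–I bond to methyl and returns to 11.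

**Step 4.** Site selectivity may be poor and the alcohol may oxidise further, since three trisubstituted olefins compete. The fallback builds the terminus by olefination and sets out from 5. N-Bromosuccinimide in aqueous THF reacts preferentially at the terminal olefin to give the bromohydrin F4, and K2CO3 in MeOH closes it to the terminal oxirane F5. H5IO6 cleaves F5 to the aldehyde F6. A Wittig reaction with 2-(triphenylphosphoranylidene)propanal gives the E enal F7, and NaBH4 with CeCl3 reduces it to 6.

**Step 11.** Turnover may be slow on an alkyne without a propargylic heteroatom, the catalyst may die before conversion is complete, and the diene may enter secondary metathesis. The fallback uses carbonyl chemistry and sets out from lactol 12. Excess vinylmagnesium bromide gives the allylic alcohol F8 (C13 epimers), and MnO2 oxidises only this allylic alcohol to the vinyl ketone F9. Non-basic methylenation with Zn, CH2Br2 and TiCl4, which tolerates free hydroxyls, returns to 15.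

**Step 13.** Cleavage of the neopentyl-type silyl ether may be slow. Long exposure could allow acyl shift from O3 to O18, or acid-induced loss of the C8 hydroxyl towards the diene. The fallback changes the order of events and sets out from 15. Bu4NF gives the triol F10, and Ac2O with pyridine and DMAP gives the 3,18-diacetate F11 with the tertiary hydroxyl untouched. Candida antarctica lipase B at neutral pH hydrolyses the more accessible primary acetate and gives 17.

## Further compounds

F1 | step 8 | methyl ester of the bicyclic 3-hydroxy-18-silyloxy acid with exocyclic C8=C17 olefin and axial C9 propanoate chain (stereocentres as in 11) | COC(=O)CC[C@@H]1[C@]2(C)CC[C@@H](O)[C@](C)(CO[Si](c3ccccc3)(c3ccccc3)C(C)(C)C)[C@H]2CCC1=C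
F2 | step 8 | free acid corresponding to F1 | OC(=O)CC[C@@H]1[C@]2(C)CC[C@@H](O)[C@](C)(CO[Si](c3ccccc3)(c3ccccc3)C(C)(C)C)[C@H]2CCC1=C
F3 | step 8 | 17-iodo analogue of lactone 11 (iodomethyl on C8) | O=C1CC[C@@H]2[C@]3(C)CC[C@@H](O)[C@](C)(CO[Si](c4ccccc4)(c4ccccc4)C(C)(C)C)[C@H]3CC[C@]2(CI)O1
F4 | step 4 | methyl (4Z,8E)-12-bromo-13-hydroxy-5,9,13-trimethyltetradeca-4,8-dienoate (racemic) | COC(=O)CC/C=C(/C)CC/C=C(\C)CCC(Br)C(C)(C)O
F5 | step 4 | methyl (4Z,8E)-11-(3,3-dimethyloxiran-2-yl)-5,9-dimethylundeca-4,8-dienoate (racemic) | COC(=O)CC/C=C(/C)CC/C=C(\C)CCC1OC1(C)C
F6 | step 4 | methyl (4Z,8E)-5,9-dimethyl-12-oxododeca-4,8-dienoate | COC(=O)CC/C=C(/C)CC/C=C(\C)CCC=O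
F7 | step 4 | methyl (4Z,8E,12E)-5,9,13-trimethyl-14-oxotetradeca-4,8,12-trienoate | COC(=O)CC/C=C(/C)CC/C=C(\C)CC/C=C(\C)C=O
F8 | step 11 | 18-[tert-butyl(diphenyl)silyl]oxy-16-norlabd-14-ene-3,8,13-triol (C13 epimers, ring stereocentres as in 11) | C=CC(O)CC[C@@H]1[C@]2(C)CC[C@@H](O)[C@](C)(CO[Si](c3ccccc3)(c3ccccc3)C(C)(C)C)[C@H]2CC[C@]1(C)O
F9 | step 11 | 18-[tert-butyl(diphenyl)silyl]oxy-3,8-dihydroxy-16-norlabd-14-en-13-one (ring stereocentres as in 11) | C=CC(=O)CC[C@@H]1[C@]2(C)CC[C@@H](O)[C@](C)(CO[Si](c3ccccc3)(c3ccccc3)C(C)(C)C)[C@H]2CC[C@]1(C)O
F10 | step 13 | (3R,4S,5S,8S,9R,10R)-labda-13(16),14-diene-3,8,18-triol | C=CC(=C)CC[C@@H]1[C@]2(C)CC[C@@H](O)[C@](C)(CO)[C@H]2CC[C@]1(C)O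
F11 | step 13 | (3R,4S,5S,8S,9R,10R)-8-hydroxylabda-13(16),14-diene-3,18-diyl diacetate | C=CC(=C)CC[C@@H]1[C@]2(C)CC[C@@H](OC(C)=O)[C@](C)(COC(C)=O)[C@H]2CC[C@]1(C)O
A1 | alternative 1 | endo Diels–Alder adduct, tricyclic anhydride with C5=C6 olefin and C3/C18 acetonide | O=C1OC(=O)[C@@]2(C)CC=C3[C@@]4(C)COC(C)(C)O[C@@H]4CC[C@@]3(C)[C@@H]12
A2 | alternative 1 | ring-A vinylcyclohexene diene (C10=C5–C6=C7) with C3/C18 acetonide | C=CC1=C(C)CC[C@H]2OC(C)(C)OC[C@]12C
A3 | alternative 1 | citraconic anhydride | CC1=CC(=O)OC1=O
A4 | alternative 2 | cis-fused 7a-methyl-3,3a,4,7a-tetrahydro-1-benzofuran-2,5-dione (lactone enone) | O=C1C[C@@H]2CC(=O)C=C[C@]2(C)O1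
A5 | alternative 2 | 3-[(1-methyl-4-oxocyclohexa-2,5-dien-1-yl)oxy]-3-oxopropanoic acid | CC1(OC(=O)CC(O)=O)C=CC(=O)C=C1
A6 | alternative 3 | cis-fused γ-lactone (carbonyl C12, ring oxygen on C8) of the trans-decalin 3,18-bis-pivalate | O=C1C[C@@H]2[C@]3(C)CC[C@@H](OC(=O)C(C)(C)C)[C@](C)(COC(=O)C(C)(C)C)[C@H]3CC[C@]2(C)O1
A7 | alternative 3 | trans-decalin C8=C9 olefin (C9 unsubstituted), 3,18-bis-pivalate | CC1=C[C@]2(C)CC[C@@H](OC(=O)C(C)(C)C)[C@](C)(COC(=O)C(C)(C)C)[C@H]2CC1
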